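The same isomer cannot both stop and keep climbing, yet in percentages of the charge it seems to do just that. The spring run is the flask asked about, followed so far; the noon run had less solid substrate.

| flask | solid substrate | remark | time |
|---|---|---|---|
| spring | 10 mM | the very flask that is asked about, followed so far |  |
| noon | 6.7 mM | run made earlier |  |
| flask | 10 mM |  | 12 h |

- spring (time / h: solid substrate / %, target / %, isomer of the product / %): 0.200: 90.5, 2.5, 1.6; 0.500: 75.4, 8.4, 3.9; 1.00: 52.9, 20.7, 12.9; 1.50: 29.5, 34.7, 21.6; 2.00: 7.5, 49.9, 28.6; 3.00: 0.4, 60.9, 33.8; 4.00: 0, 61.5, 33.6
- noon (time / h: solid substrate / %, target / %, isomer of the product / %): 1.50: 0, 51.8, 31.1; 3.00: 0, 56.8, 37.0; 5.00: 0, 53.7, 39.8; 6.00: 0, 51.5, 41.4; 8.00: 0, 50.4, 42.7; 10.0: 0.5, 48.9, 44.7; 12.0: 0, 48.5, 46.7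

(scatter of a reading: 0.5 percentage points)

- at the start none of the solid substrate is in solution
- what has only dissolved of solid substrate counts as not reacted
- a reading or a percentage of target counts all its forms, free or not
- the reaction counts as stopped when no species that holds the solid substrate changes by six tenths of a point or more over the second half of the time

1. the state of affairs at 12 h: stopped, and by what, or still going (for what has run out or reacted, a solid counts together with what of it has only dissolved) (forward and back rates have come level / it is still moving / all of the solid substrate has reacted)
2. part of the solid substrate that has turned into other species by 12 h (what has only dissolved does not count)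
3. the target standing at 12 h, as a percentage of the solid substrate charged
4. the isomer of the product standing at 12 h, as a percentage of the solid substrate charged

The spring isomer reads 33.8% at 3.00 h and 33.6% at 4.00 h, while the noon isomer goes from 37.0% at 3.00 h to 46.7% at 12.0 h. The two fit once I turn percent into concentration. The spring plateau reads 3.37 mM, and I call this the standing level of the isomer, the concentration at which the spring isomer stopped rising. The last noon reading of the isomer is 3.13 mM, below that level, so the noon rise does not clash with the spring plateau; the same level stands for 50.3% of the noon charge.

The spring isomer reads level from 3.00 h, when the solid reads 0.4%, so I expect this flask to stand still, with forward and back rates level. The spring readings at 4.00 h leave 4.90% missing, or 0.490 mM, which I read as dissolved, unreacted substrate. I reckon the two smaller shares and take them from the charge: isomer 33.7%, conversion 95.1%, and target as the remainder, 61.4%, more than the isomer.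

The forecast differs: it holds that “target slowly isomerises to its isomer” and says it is still moving, with conversion 95%, target 54% and isomer 41%.

The flask gives this at 12 h: forward and back rates have come level, which is thermodynamic control, with conversion 95.6%, target 61.6% and isomer 34.0%.

    starting material ⇌ target (K = 2.20, k = 8.10 × 10⁻⁴ s⁻¹)
    starting material ⇌ isomer of the product (K = 7.70, k = 3.70 × 10⁻⁴ s⁻¹)
    crystals ⇌ target, rate k3*(cs3 - [target]) while solid is left; crystals form when [target] > cs3 (solubility = 0.970 mM, k = 0.0190 s⁻¹)
    solid substrate ⇌ starting material, rate k4*(cs4 - [starting material]) while solid is left; crystals form when [starting material] > cs4 (solubility = 9.30 mM, k = 1.60 × 10⁻⁴ s⁻¹)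

Crystals hold 51.9% of this flask's charge at 12.0 h, counted within the target. The same reckoning on the neighbour charged with 4.0 mM gives isomer 84.2%, missing part 12.2% and target 3.50%. That neighbour in fact holds isomer 69.2%, which is 2.77 mM, short of the level, with starting material 9.50% and target 21.3%. Its crystals stand at 0%.

All runs were generated by integration for substances that don't exist; the scatter is artificial.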